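The numbers are invented.

The constants below describe a radical chain in which partner, at 0.800 M, is charged at less than substrate, at 1.0 M, so partner is the limiting reagent in both flasks.

    substrate + second chain carrier → released group + first chain carrier (k1 = 51800 /M/s)
    partner + first chain carrier → product + second chain carrier (k2 = 2.97 × 10⁵ /M/s)
    substrate + initiating radical → capped initiator + first chain carrier (k3 = 3.28 × 10⁵ /M/s)
    scavenger + released group → scavenged by-product (k4 = 0.532 /M/s)
    2 second chain carrier → ended chains A (k5 = 4.1 × 10⁶ /M/s)
    first chain carrier + radical scavenger → ended chains C (k6 = 8.07 × 10⁷ /M/s)
    initiator → 2 initiating radical (k7 = 0.00107 /s)
    substrate + released group ⇌ idle adduct, settled at all times (K8 = 0.67 /M)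
    first chain carrier → ended carrier (k9 = 163 /s)
    partner → decomposed reagent (k10 = 0.00121 /s)
    2 first chain carrier → ended chains B (k11 = 2 × 10⁸ /M/s)

- delta: substrate 1.0 M; partner 0.800 M; scavenger 0.800 M; initiator 5.0 mM; radical scavenger 0.20 mM; time 20 min
- beta: substrate 1.0 M; partner 0.800 M; scavenger 1.00 M; initiator 5.0 mM; radical scavenger 0.20 mM; time 20 min

- part of the substrate that has reacted at the end, delta
- part of the substrate that has reacted at the end, beta
- what raising the concentration of scavenger from its lowest to its highest value here does to the part of the substrate that has reacted (changes below 5 percentage points count as none) (no change / it rises / it falls)

- percent here means substrate units held: one ended chains B counts as two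
- what is said of released group includes idle adduct
- a step written with two of one species runs at k times the square of its concentration and takes two of it each time
- run time (delta): 20 min

Minutes of the meeting. I proposed following one partner molecule. It has two exits: the chain step with first chain carrier, which gives product, and decomposition at 0.00121 /s. A colleague asked how fast the chain exit is. I answered from the radical balance for delta. At the start of delta, radicals are made at 1.07 × 10⁻⁵ M/s. First chain carrier ends by its first-order step at 163 /s. That balance puts it at 6.56 × 10⁻⁸ M. Meeting itself then costs it 26.3 /s, which is slower than the first-order ending. So the pull p, the carrier level times the chain constant, is 0.0195 /s in delta. That gives 94.2%. This is the share f, the chance that a partner molecule leaves as product, p over the sum of both exits.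

The colleague objected that initiator decays. I replied that the partner's lifetime in delta, 48.3 s, is shorter than the initiator's half-life of 11 min. A second objection concerned radical scavenger. At its charge it takes carrier at 16100 /s, faster than the carrier's own ending. So I set the pull to nothing for a lag τ of 18.7 s in delta. Decomposition alone acts then, and 97.8% of the partner survives it. Product in delta comes to 0.736 M. Radicals capped on substrate add 0.00723 M. I committed to 74.4% for delta.

The colleague then asked about beta. The share f contains no scavenger, and released group enters no step that makes a carrier. Even the delta charge exceeds the released group expected. So I committed to the same figure for beta, and to no change.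

The forecast gave 73% for delta, 73% for beta and no change, holding that “The scavenger only clears released group”.

The simulation gives 73.3% for delta and 73.3% for beta, a shift of 0 percentage points: no change. My delta figure stands 1.1 points higher. Now take the neighbouring flask, which is delta with 0.020 M of initiator. In that flask the reckoned pull becomes 0.0780 /s, the lag 4.67 s and the share 98.5%. The reckoning therefore gives that flask 0.783 M of product. At 20.0 min, that flask holds product at 77.7% of the substrate charged.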